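The earlier runs and the new flask are calculated for substances that don't exist; noise was put on by code.

At the time of reading, 3.0 h, 5.0 h or 6.0 h, I want to know how much J has already gone over to Q. The steps considered are D + L → J, D + L → X, L + J → E, J ⇌ Q, L → G and L ⇌ Z.

| setting | oak | elm | maple | ochre | grey | blue |
|---|---|---|---|---|---|---|
| D | 0.080 M | 0.18 M | 0.12 M | 0.12 M | 0.12 M | 0.12 M |
| L | 1.2 equiv | 1.2 equiv | 0.60 equiv | 1.20 equiv | 1.20 equiv | 1.20 equiv |
| remark | run made earlier | run made earlier | run made earlier |  |  |  |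
| time |  |  |  | 3.0 h | 5.0 h | 6.0 h |

| run | time / h | X / % | E / % | Q / % | D / % | J / % |
|---|---|---|---|---|---|---|
| oak | 0.667 | 0 | 0 | 0 | 29 | 70 |
| oak | 1.33 | 4 | 0 | 3 | 15 | 80 |
| oak | 2.00 | 3 | 3 | 0 | 11 | 83 |
| oak | 3.00 | 2 | 0 | 4 | 8 | 86 |
| oak | 4.00 | 3 | 1 | 6 | 7 | 82 |
| elm | 0.250 | 4 | 0 | 0 | 30 | 67 |
| elm | 0.500 | 1 | 2 | 0 | 16 | 78 |
| elm | 1.00 | 2 | 2 | 3 | 7 | 88 |
| elm | 2.00 | 3 | 3 | 5 | 1 | 89 |
| elm | 4.00 | 3 | 1 | 6 | 1 | 90 |
| maple | 0.667 | 2 | 3 | 0 | 53 | 45 |
| maple | 1.33 | 3 | 0 | 2 | 45 | 48 |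
| maple | 2.00 | 2 | 0 | 3 | 44 | 52 |
| maple | 3.00 | 3 | 0 | 4 | 45 | 51 |
| maple | 4.00 | 2 | 1 | 5 | 42 | 50 |

(readings scatter by 1.5 percentage points)

- reactions considered so far: D + L -> X; D + L -> J; L + J -> E; J <-> Q; L -> G; L <-> Z

1. which of these there is most of at the end, counted by the D in it, ochre (X / J / Q / D)
2. which of these there is most of at the end, counted by the D in it, grey (X / J / Q / D)
3. which of these there is most of at the end, counted by the D in it, blue (X / J / Q / D)
4. the largest of these amounts at the end, in percent of the D charged, ochre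
5. the largest of these amounts at the end, in percent of the D charged, grey
6. the largest of these amounts at the end, in percent of the D charged, blue

In the first instants D goes over to J by D + L → J: oak reads J 70% at 0.667 h. X stays small, 3% at oak's last reading. Maple still reads D 42% at its last reading, with L, at 0.60 equiv, as the limiting reagent.

In the middle D tails off. The last readings are 7% in oak and 1% in elm, while E reads 1% in elm.

At the last reading of elm, J and Q hold nearly all of the D charged, so I follow the slow leak J → Q next.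

I average c(Q)/c(J) at the last reading of the three runs and divide by that time. This gives a leak rate of 0.0200 h⁻¹, a rough reading, since the scatter is 1.5 percentage points on Q of 6% in elm. I carry its inverse form, the decade time 5.00 h, the hours for Q to stand one power of ten below J. On logarithmic axes, I take log c(Q)/c(J) to climb in step with log t while Q stays small beside J.

So I reckon c(Q)/c(J) at 6.00%, 10.00% and 12.0%. The J + Q pool at the last readings of oak and elm averages 92.0%, which by my reckoning puts J at 86.8%, 83.6% and 82.1%.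

The forecast names J for each flask, at 88%, 86.5% and 86%: “J is therefore the largest species throughout”. My grey figure lies lower than its 86.5%.

J leads at 86.2% in ochre, 83.9% in grey and 82.3% in blue.

    D + L → X (k = 0.0250 M⁻¹ min⁻¹)
    D + L → J (k = 0.600 M⁻¹ min⁻¹)
    L + J → E (k = 0.00210 M⁻¹ min⁻¹)
    J ⇌ Q (K = 8.10, k = 3.90 × 10⁻⁴ min⁻¹)
    L → G (k = 2.20 × 10⁻⁶ min⁻¹)
    L ⇌ Z (K = 2.00, k = 0.00400 min⁻¹)

In blue, the reverse step Q to J makes no difference to J at the asked time. Grey is read at 5.0 h, against a decade time of 5.00 h, and its c(Q)/c(J) is 11.2%. The neighbour of grey with 0.480 equiv of L still holds D 54.0%, yet at 5.00 h its c(Q)/c(J) is 11.4%.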